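**Plan**

1. Retrosynthesis, late cuts: the enal goes back to a silyl-protected allylic CH2OH, the two tiglate C–O bonds to a diol, and the side-chain carbinol to the acetyl ketone.
2. Ring-opening cut: C2–C3 of the dihydrofuran ring. C3(OH)–C2(O1)–C(=CH2) is a homoallylic alcohol array, and its exocyclic methylene lies exactly where an SE2′ allylation of the aryl aldehyde carbon (C3) by a γ-aryloxy allylsilane (C2) leaves the alkene.
3. The enol ether precursor is cut at O1–C2 into 5-acetylsalicylaldehyde and a C4 alkenyl iodide, itself assembled from propargyl alcohol, Me3SiCH2MgCl and iodine.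
4. Forward: C4 fragment (two steps), O-vinylation of the phenol, closure of the dihydrofuran ring onto the existing benzene ring, ketone reduction, double tigloylation, desilylation, oxidation to the enal.
5. Stereochemistry: C3 by catalyst control (chiral counter-anion) and C2 by an open antiperiplanar transition state (trans) in the ring closure; the side-chain (R)-carbinol by Ru-catalysed asymmetric transfer hydrogenation; the E-tiglates come from tigloyl chloride.

Key step: step 4

Assumptions: 5-acetyl-2-hydroxybenzaldehyde (6) is taken as a catalogue compound; in step 4 the (S,S)-acid is taken to leave the Re face of the formyl group open, and its (R,R)-antipode would be used if the sense of induction proves opposite.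

**Step 1**
Reactants: 1 propargyl alcohol; 2 (trimethylsilyl)methylmagnesium chloride
Product: 4 (2E)-3-iodo-2-[(trimethylsilyl)methyl]prop-2-en-1-ol, via alkenylmagnesium chloride alkoxide 3 (not isolated)
Conditions: 2 (2.5 equiv), CuI (10 mol%), THF/Et2O, 0 °C to rt; then I2, −78 to 0 °C; aq. Na2S2O3
Reagents that add atoms: iodine, II
Why: Copper-catalysed carbomagnesiation of the propargylic magnesium alkoxide (Duboudin-type) puts the Me3SiCH2 group on the internal carbon and magnesium on the terminal carbon cis to CH2O in a five-membered chelate, so iodinolysis with retention should place iodine cis to CH2OH (E by the CIP rules, since CH2Si outranks CH2O).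

**Step 2**
Reactants: 4 (2E)-3-iodo-2-[(trimethylsilyl)methyl]prop-2-en-1-ol
Product: 5 tert-butyl({(2E)-3-iodo-2-[(trimethylsilyl)methyl]prop-2-en-1-yl}oxy)dimethylsilane
Conditions: TBSCl, imidazole, DMF, 0 °C to rt
Reagents that add atoms: tert-butyldimethylsilyl chloride, CC(C)(C)[Si](C)(C)Cl
Why: Standard imidazole-mediated silylation of a primary alcohol masks the future aldehyde carbon at the alcohol level and prevents self-coupling of the hydroxy iodide in step 3.

**Step 3**
Reactants: 5 tert-butyl({(2E)-3-iodo-2-[(trimethylsilyl)methyl]prop-2-en-1-yl}oxy)dimethylsilane; 6 5-acetyl-2-hydroxybenzaldehyde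
Product: 7 5-acetyl-2-{[(1E)-2-({[tert-butyl(dimethyl)silyl]oxy}methyl)-3-(trimethylsilyl)prop-1-en-1-yl]oxy}benzaldehyde
Conditions: CuI (10 mol%), N,N-dimethylglycine hydrochloride (30 mol%), Cs2CO3, 1,4-dioxane, 70 °C
Reagents that add atoms: none
Why: Ullmann-type copper-catalysed C–O coupling of a phenol with an alkenyl iodide proceeds with retention of alkene geometry and should give the (E)-aryl enol ether, with the allylsilane carbon three atoms from the formyl carbon.

**Step 4**
Reactants: 7 5-acetyl-2-{[(1E)-2-({[tert-butyl(dimethyl)silyl]oxy}methyl)-3-(trimethylsilyl)prop-1-en-1-yl]oxy}benzaldehyde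
Product: 9 1-[(2R,3S)-2-(3-{[tert-butyl(dimethyl)silyl]oxy}prop-1-en-2-yl)-3-hydroxy-2,3-dihydro-1-benzofuran-5-yl]ethan-1-one, via trimethylsilyl ether 8 (not isolated)
Conditions: (S,S)-IDPi acid (N-triflyl imidodiphosphorimidate built from two 3,3′-diaryl-(S)-BINOL units, 2 mol%), pre-silylated with methallyltrimethylsilane (2 mol%), toluene, −78 to −40 °C; then K2CO3 (cat.), MeOH, 0 °C
Reagents that add atoms: none
Why: Proposed new method: the silylated chiral acid transfers Me3Si+ to the formyl oxygen, the enol-ether carbon of the allylsilane (γ to silicon) attacks the resulting silyloxocarbenium in SE2′ fashion with the positive charge at the central carbon stabilised by the C–Si bond, and loss of Me3Si+ to the counter-anion creates the exocyclic methylene and turns the catalyst over, giving the C3 trimethylsilyl ether 8. The closest known reaction types are the intermolecular Hosomi–Sakurai allylation of aromatic aldehydes with 2-substituted allylsilanes under chiral-anion silylium catalysis and the Lewis-acid-promoted intramolecular cyclisation of γ-alkoxyallylstannanes onto aldehydes, which gives trans-2-alkenyl-3-hydroxy cyclic ethers. The dihydrofuran ring closes in the 5-exo-trig mode with respect to both the C=O and the C=C bond. C3 is set by the confined chiral anion, expected to leave the Re face of the ion-paired formyl group open (3S), and C2 is set relative to C3 by the open antiperiplanar arrangement of C=O and C=C across the forming bond, which keeps the silylated oxygen and the branched propenyl group on opposite faces of the nascent ring (Si face of the enol-ether carbon, 2R, trans). The step needs site selectivity for the formyl over the acetyl group, secured because only the formyl carbon can be reached in a five-membered closure, and regioselectivity for attack through the oxygen-bearing carbon and not through the central carbon (six-membered oxocarbenium closure), secured by the β-silicon effect and by the para-acetyl group, which makes the aryloxy oxygen a poor oxocarbenium donor. Pre-silylation of the acid and rigorous exclusion of protic impurities guard the allylsilane enol ether against protodesilylation.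

**Step 5**
Reactants: 9 1-[(2R,3S)-2-(3-{[tert-butyl(dimethyl)silyl]oxy}prop-1-en-2-yl)-3-hydroxy-2,3-dihydro-1-benzofuran-5-yl]ethan-1-one
Product: 10 (2R,3S)-2-(3-{[tert-butyl(dimethyl)silyl]oxy}prop-1-en-2-yl)-5-[(1R)-1-hydroxyethyl]-2,3-dihydro-1-benzofuran-3-ol
Conditions: RuCl(p-cymene)[(R,R)-N-tosyl-1,2-diphenylethylenediamine] (1 mol%), HCO2Na, H2O/MeOH, 40 °C
Reagents that add atoms: none
Why: Noyori asymmetric transfer hydrogenation of the aryl methyl ketone through the outer-sphere Ru–H/N–H transition state with the (R,R)-ligand should give the (R)-carbinol under catalyst control, independent of the ring stereocentres, and leaves the alkene and silyl ether untouched.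

**Step 6**
Reactants: 10 (2R,3S)-2-(3-{[tert-butyl(dimethyl)silyl]oxy}prop-1-en-2-yl)-5-[(1R)-1-hydroxyethyl]-2,3-dihydro-1-benzofuran-3-ol; 11 tigloyl chloride [(2E)-2-methylbut-2-enoyl chloride]
Product: 12 (1R)-1-[(2R,3S)-2-(3-{[tert-butyl(dimethyl)silyl]oxy}prop-1-en-2-yl)-3-{[(2E)-2-methylbut-2-enoyl]oxy}-2,3-dihydro-1-benzofuran-5-yl]ethyl (2E)-2-methylbut-2-enoate
Conditions: 11 (3 equiv), pyridine, DMAP (cat.), CH2Cl2, 0 °C to rt
Reagents that add atoms: none
Why: Pyridine/DMAP-mediated O-acylation of both secondary benzylic alcohols by the (E)-acyl chloride occurs with retention at both carbinol carbons and keeps the tiglate geometry.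

**Step 7**
Reactants: 12 (1R)-1-[(2R,3S)-2-(3-{[tert-butyl(dimethyl)silyl]oxy}prop-1-en-2-yl)-3-{[(2E)-2-methylbut-2-enoyl]oxy}-2,3-dihydro-1-benzofuran-5-yl]ethyl (2E)-2-methylbut-2-enoate
Product: 13 (1R)-1-[(2R,3S)-2-(3-hydroxyprop-1-en-2-yl)-3-{[(2E)-2-methylbut-2-enoyl]oxy}-2,3-dihydro-1-benzofuran-5-yl]ethyl (2E)-2-methylbut-2-enoate
Conditions: HF·pyridine, pyridine, THF, 0 °C
Reagents that add atoms: none
Why: Fluoride-driven cleavage of the primary silyl ether under pyridine-buffered conditions should leave the two benzylic tiglates intact.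

**Step 8**
Reactants: 13 (1R)-1-[(2R,3S)-2-(3-hydroxyprop-1-en-2-yl)-3-{[(2E)-2-methylbut-2-enoyl]oxy}-2,3-dihydro-1-benzofuran-5-yl]ethyl (2E)-2-methylbut-2-enoate
Product: 14 (1R)-1-[(2R,3S)-3-{[(2E)-2-methylbut-2-enoyl]oxy}-2-(3-oxoprop-1-en-2-yl)-2,3-dihydro-1-benzofuran-5-yl]ethyl (2E)-2-methylbut-2-enoate
Conditions: activated MnO2, CH2Cl2, rt
Reagents that add atoms: none
Why: Chemoselective MnO2 oxidation of the primary allylic alcohol under neutral conditions should give the 2-substituted acrolein without epimerising C2 or ionising the benzylic esters.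

**Compound list**

1 | propargyl alcohol | C#CCO | starting material
2 | (trimethylsilyl)methylmagnesium chloride | C[Si](C)(C)C[Mg]Cl | starting material
3 | chloromagnesium (2E)-3-(chloromagnesio)-2-[(trimethylsilyl)methyl]prop-2-en-1-olate (not isolated) | Cl[Mg]/C=C(/C[Si](C)(C)C)CO[Mg]Cl | intermediate
4 | (2E)-3-iodo-2-[(trimethylsilyl)methyl]prop-2-en-1-ol | I/C=C(/C[Si](C)(C)C)CO | intermediate
5 | tert-butyl({(2E)-3-iodo-2-[(trimethylsilyl)methyl]prop-2-en-1-yl}oxy)dimethylsilane | I/C=C(/C[Si](C)(C)C)CO[Si](C)(C)C(C)(C)C | intermediate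
6 | 5-acetyl-2-hydroxybenzaldehyde | CC(=O)c1ccc(O)c(C=O)c1 | starting material
7 | 5-acetyl-2-{[(1E)-2-({[tert-butyl(dimethyl)silyl]oxy}methyl)-3-(trimethylsilyl)prop-1-en-1-yl]oxy}benzaldehyde | CC(=O)c1ccc(O/C=C(/C[Si](C)(C)C)CO[Si](C)(C)C(C)(C)C)c(C=O)c1 | intermediate
8 | 1-[(2R,3S)-2-(3-{[tert-butyl(dimethyl)silyl]oxy}prop-1-en-2-yl)-3-[(trimethylsilyl)oxy]-2,3-dihydro-1-benzofuran-5-yl]ethan-1-one (not isolated) | C=C(CO[Si](C)(C)C(C)(C)C)[C@H]1Oc2ccc(C(C)=O)cc2[C@@H]1O[Si](C)(C)C | intermediate
9 | 1-[(2R,3S)-2-(3-{[tert-butyl(dimethyl)silyl]oxy}prop-1-en-2-yl)-3-hydroxy-2,3-dihydro-1-benzofuran-5-yl]ethan-1-one | C=C(CO[Si](C)(C)C(C)(C)C)[C@H]1Oc2ccc(C(C)=O)cc2[C@@H]1O | intermediate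
10 | (2R,3S)-2-(3-{[tert-butyl(dimethyl)silyl]oxy}prop-1-en-2-yl)-5-[(1R)-1-hydroxyethyl]-2,3-dihydro-1-benzofuran-3-ol | C=C(CO[Si](C)(C)C(C)(C)C)[C@H]1Oc2ccc([C@@H](C)O)cc2[C@@H]1O | intermediate
11 | tigloyl chloride, (2E)-2-methylbut-2-enoyl chloride | C/C=C(\C)C(=O)Cl | starting material
12 | (1R)-1-[(2R,3S)-2-(3-{[tert-butyl(dimethyl)silyl]oxy}prop-1-en-2-yl)-3-{[(2E)-2-methylbut-2-enoyl]oxy}-2,3-dihydro-1-benzofuran-5-yl]ethyl (2E)-2-methylbut-2-enoate | C=C(CO[Si](C)(C)C(C)(C)C)[C@H]1Oc2ccc([C@@H](C)OC(=O)/C(C)=C/C)cc2[C@@H]1OC(=O)/C(C)=C/C | intermediate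
13 | (1R)-1-[(2R,3S)-2-(3-hydroxyprop-1-en-2-yl)-3-{[(2E)-2-methylbut-2-enoyl]oxy}-2,3-dihydro-1-benzofuran-5-yl]ethyl (2E)-2-methylbut-2-enoate | C=C(CO)[C@H]1Oc2ccc([C@@H](C)OC(=O)/C(C)=C/C)cc2[C@@H]1OC(=O)/C(C)=C/C | intermediate
14 | (1R)-1-[(2R,3S)-3-{[(2E)-2-methylbut-2-enoyl]oxy}-2-(3-oxoprop-1-en-2-yl)-2,3-dihydro-1-benzofuran-5-yl]ethyl (2E)-2-methylbut-2-enoate | C=C(C=O)[C@H]1Oc2ccc([C@@H](C)OC(=O)/C(C)=C/C)cc2[C@@H]1OC(=O)/C(C)=C/C | target

**Step count and risks**

Total steps: 8. Longest linear sequence: 8 steps (1 to 14).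

Step 4 (proposed new method) is the riskiest. The chiral ion pair may discriminate the formyl faces poorly in an intramolecular setting, closure through the central alkene carbon may compete, and the allylsilane enol ether may be protodesilylated before it cyclises. The fallback uses known chemistry and sets out from 7. Treatment with BF3·OEt2 (CH2Cl2, −78 °C), the established Lewis-acid-promoted intramolecular allylsilane–aldehyde cyclisation through the same open transition state, should give the racemic trans alcohol F1. Kinetic resolution by lipase-catalysed acetylation (Burkholderia cepacia lipase, vinyl acetate, MTBE, 30 °C) is expected, by the empirical rule for secondary benzylic alcohols with the aryl ring as the large group, to acylate the (3S)-enantiomer to the (2R,3S)-acetate F2 and leave the (2S,3R)-alcohol F3. After chromatographic separation, methanolysis of F2 (K2CO3, MeOH, 0 °C) comes back to the route at 9.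

Step 3 is next. The electron-poor, chelating phenoxide may couple sluggishly, and prolonged heating with carbonate base may start aldol condensation between acetyl and formyl groups. The fallback sets out from 5. Iodine–lithium exchange (t-BuLi, Et2O, −78 °C), trapping with B(OiPr)3 and mild aqueous work-up should give the alkenylboronic acid F4. Chan–Lam coupling of F4 with 6 (Cu(OAc)2, pyridine, 4 Å molecular sieves, CH2Cl2, air, room temperature) forms the same C–O bond by an oxidative divalent-copper pathway without carbonate base or heating, and comes back to the route at 7.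

Step 6 is third. Acylation of the hindered C3 hydroxyl by the α-branched acyl chloride may stay incomplete, and forcing conditions may ionise the p-alkoxybenzylic position (loss of configuration or elimination) or deconjugate the acyl group through a vinylketene. The fallback sets out from 10. Both hydroxyls are esterified with the unhindered 2-(diethoxyphosphoryl)propanoic acid (EDC·HCl, DMAP, CH2Cl2) to the bis(phosphonopropanoate) F5. A twofold Horner–Wadsworth–Emmons olefination of F5 with acetaldehyde (LiCl, DBU, MeCN, 0 °C) then builds both (E)-2-methylbut-2-enoates in place and comes back to the route at 12.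

**Further compounds**

F1 | step 4 | racemic trans-alcohol, 1:1 mixture of 9 and its enantiomer | C=C(CO[Si](C)(C)C(C)(C)C)[C@H]1Oc2ccc(C(C)=O)cc2[C@@H]1O.C=C(CO[Si](C)(C)C(C)(C)C)[C@@H]1Oc2ccc(C(C)=O)cc2[C@H]1O
F2 | step 4 | (2R,3S)-5-acetyl-2-(3-{[tert-butyl(dimethyl)silyl]oxy}prop-1-en-2-yl)-2,3-dihydro-1-benzofuran-3-yl acetate | C=C(CO[Si](C)(C)C(C)(C)C)[C@H]1Oc2ccc(C(C)=O)cc2[C@@H]1OC(C)=O
F3 | step 4 | 1-[(2S,3R)-2-(3-{[tert-butyl(dimethyl)silyl]oxy}prop-1-en-2-yl)-3-hydroxy-2,3-dihydro-1-benzofuran-5-yl]ethan-1-one | C=C(CO[Si](C)(C)C(C)(C)C)[C@@H]1Oc2ccc(C(C)=O)cc2[C@H]1O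
F4 | step 3 | [(1E)-2-({[tert-butyl(dimethyl)silyl]oxy}methyl)-3-(trimethylsilyl)prop-1-en-1-yl]boronic acid | OB(O)/C=C(/C[Si](C)(C)C)CO[Si](C)(C)C(C)(C)C
F5 | step 6 | (1R)-1-[(2R,3S)-2-(3-{[tert-butyl(dimethyl)silyl]oxy}prop-1-en-2-yl)-3-{[2-(diethoxyphosphoryl)propanoyl]oxy}-2,3-dihydro-1-benzofuran-5-yl]ethyl 2-(diethoxyphosphoryl)propanoate, mixture of epimers at the phosphonate-bearing carbons | C=C(CO[Si](C)(C)C(C)(C)C)[C@H]1Oc2ccc([C@@H](C)OC(=O)C(C)P(=O)(OCC)OCC)cc2[C@@H]1OC(=O)C(C)P(=O)(OCC)OCC
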